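## Structural features

The target is a trans-fused hydroazulene (guaiane): a cyclopentane (C1–C5) shares the C1–C5 bond with a cycloheptane (C1, C5–C10), and the C8 oxygen carries a 4-hydroxybenzoyl group. There are seven stereocentres in two contiguous groups, C10–C1–C5–C4–C3 around the ring fusion and C7–C8 on the far side of the large ring. C10 (tertiary carbinol) and C4 (methyl-bearing epoxide carbon) are fully substituted. H-1 is trans to H-5; the C10 hydroxyl is cis to H-1 and to the C3–C4 epoxide; the C8 ester oxygen is trans to both the C10 hydroxyl and the C7 isopropyl. The fragile groups are the trisubstituted epoxide (acid), the tertiary alcohol (dehydration), the aryl ester (base, organometallics) and the free phenol. The carbon skeleton is not the hard part. The difficulty is oxygen at C8, a methylene with no neighbouring activating group, its trans relation to the C10 hydroxyl, and a C3–C4 olefin placed regio- and face-selectively next to the ring fusion. The key step uses the 1,3-relation C10(O)–C9–C8 inside the seven-membered ring: a silicon hydride hung on the C10 oxygen can reach the C8–H bond that is cis to it, so the tertiary alcohol becomes the directing group for C8 oxygenation.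

## Logic of the disconnections

26 to 25: the phenol O–Si bond is cut. A silyl ether keeps the phenol out of the Mitsunobu activation and away from the vanadium catalyst. The forward step must spare the aryl ester and the epoxide, hence buffered fluoride.

25 to 24: both epoxide C–O bonds (C3–O, C4–O) are cut. This removes two stereocentres and leaves the only olefin of the molecule. The forward step must deliver oxygen to the α face, which is the face of the C10 hydroxyl, so a hydroxyl-directed epoxidation is required.

24 to 20 and 23: the C8–O(acyl) bond is cut as an alkyl–oxygen bond with inversion. The silicon route necessarily gives the C8 oxygen cis to the C10 oxygen, and the target has it trans; an inverting esterification corrects this and attaches the aromatic acid in one operation. The forward step needs SN2 displacement at a hindered secondary carbinol to beat elimination, with the tertiary alcohol left alone.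

23 to 21: the phenol O–Si bond is cut. The forward step must silylate the phenol and leave the carboxylic acid free.

20 back to 15 (through 19, 18, 17, 16): the C3–H bond is traced to C3–OTf and then to the C3 ketone. The olefin position then depends only on the enolisation direction of a 2-methylcyclopentanone, and the reagent that forms the enol ether also masks both hydroxyls. This is why the ester is introduced after, not before, the olefin: no ester, phenol or free alcohol is present when the enolate and the triflating agent are used. The forward steps need enolisation toward C4 and a reduction that does not move the double bond.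

15 to 14: the two ketal C–O bonds are cut. The forward hydrolysis must leave the tertiary alcohol intact.

14 to 13: the C8–O bond is traced to a C8–Si bond. Oxidation of C–Si occurs with retention, so the cis-1,3-diol is fixed by the ring in 13. The forward step must oxidise a hindered secondary C–Si bond.

13 to 12: the C8–Si bond is cut, opening the oxasilolane. The problem becomes the 8-deoxy skeleton. The forward step must choose C8 over C2 and the C8–H bond cis to the C10 oxygen.

12 to 10 and 11: the Si–O bond is cut. The forward step must stop at the mono-alkoxy(hydrido)silane.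

10 to 9 to 8: the ketal is removed, then the C5–H and C4–H bonds are cut to return the C4=C5 enone. The forward reduction must give the trans ring fusion. The ketal is kept because it is inert to the iridium hydride and is the only element that biases C8 over C2.

8 to 7: the photorearrangement is reversed (C5–C10 reconnected, C1–C5 and C10–O cut). The hydroazulene becomes a decalin dienone, so the 5/7 problem becomes a Robinson annulation problem. The forward step must follow the 5/7 pathway (secured by the 4-methyl group) and transfer the C10 configuration stereospecifically to C10 and C1.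

7 to 6: the C1=C2 double bond is removed. The forward dehydrogenation must give the cross-conjugated, not the linear, dienone.

6 to 2 and 3 (through 5 and 4): the C4=C5 bond (aldol) and the C1–C10 bond (Michael) are cut. The forward Michael addition must place the new chain cis to the isopropyl, so that the angular methyl is trans to it.

2 to 1: hydrogen is removed. The C7 stereocentre comes from the chiral pool; the (S)-enantiomer is the one that leads to the required absolute configuration.

## Other disconnections considered

Alternative 1: The cut is C5–C1 and C5–C6, taking the seven-membered ring back to a benzene ring and C5 to a diazo carbon in the aryl diazoketone A1. In the forward step Rh2(OAc)4 or Rh2(PTTL)4 (divalent rhodium; PTTL enantiomer chosen for the C5 configuration of A2) would form a carbenoid from A1 that adds to the unsubstituted ipso/ortho bond; opening of the norcaradiene would give the dihydroazulenone A2.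
- In its favour: fourteen of the fifteen skeletal carbons and the C8 oxygen (as the methoxy group) come from a cheap aromatic monoterpene ether, and both rings are formed in one catalytic step.
- Better than the chosen plan: the C8 oxygen is placed by the substitution pattern of an arene, not by C–H activation, and the bicyclic core is reached in fewer steps than 9.
- Against it: A2 is almost flat. It has one stereocentre (C5), which is α to the ketone and doubly allylic and so can be lost by enolisation or hydrogen shifts. C1, C7, C8 and C10 would then have to be set on a cycloheptatriene by reductions and a hydration with little to guide them.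
- Against it: the C15 methyl must be added to the C4 ketone and the resulting tertiary alcohol dehydrated, a regiochemical problem at least as hard as the enolisation in the chosen route.
- Against it: addition on the methyl-bearing side, aromatic C–H insertion and acid-induced rearrangement of A2 are possible diversions.
- Comparison: the chosen plan is longer to the core, but takes C7 from the chiral pool and C10/C1 from a stereospecific rearrangement. The alternative is mechanistically elegant, but its step economy would be lost in the later stereochemical work.

Alternative 2: The cut is C5–C1, C6–C7 and C10–O, giving the acyclic (E)-enynone A3. In the forward step AuCl (monovalent gold) would activate the terminal alkyne; the alkene would attack it (C5–C1), the ketone oxygen would add to C10, and the resulting alkenyl–metal carbon C6 would close onto C7, giving the oxygen-bridged tricycle A4.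
- In its favour: two C–C bonds, one C–O bond, both carbocycles and the C1/C10 relation are formed in one isomerisation with full atom economy.
- Better than the chosen plan: the C8 oxygen in A4 already has the final configuration relative to the C10 oxygen, so no inversion is needed. In ring construction per step it is clearly superior.
- Against it: the target has no C7–O–C10 bridge. C7 must become a CH carrying the isopropyl on the face the bridge oxygen occupies in A4, which means a net inverting removal of a tertiary allylic oxygen.
- Against it: C4 lacks its methyl (oxidation, methyl addition and a regioselective dehydration would be needed), and the C5=C6 olefin must be reduced to a trans ring fusion.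
- Against it: A3 needs two separately made stereocentres.
- Comparison: the chosen plan has a less certain key step and a more linear skeleton synthesis. After its key step, however, only functional-group operations of known type remain, whereas A4 needs corrections of oxidation level and configuration at C7, C4 and C5 that would probably outnumber them.

Alternative 3: The cut is C5–C6 and C7–C8 (the two bonds of a photocycloaddition), with C5–C8 reconnected; the seven-membered ring goes back to the 2-acetylcyclopentanone A5 and 3-methylbut-1-ene A6. In the forward step irradiation of enolised A5 with A6 would give a cyclobutanol whose retro-aldol opening expands the ring to the cycloheptanone A7. Numbered from the ring carbonyl, A7 is 4-acetyl-5-allyl-2-isopropyl-6-methyl-6-silyloxycycloheptanone. The ring ketone is C8, next to the isopropyl carbon C7; a name that puts the methyl/silyloxy carbon next to the carbonyl would describe a different constitution.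
- In its favour: C8 arrives as a ketone, and the C10 carbinol and C1 are set early on a five-membered ring.
- Better than the chosen plan: C8 needs no C–H oxidation and no inversion, since reduction to the alcohol trans to the isopropyl is the thermodynamically favoured outcome.
- Better than the chosen plan: after cleavage of the allyl group, a reductive carbonyl coupling with the acetyl group would form the C3=C4 olefin with no regiochemical ambiguity.
- Against it: intermolecular [2+2] addition of a monosubstituted alkene gives little control of head-to-head versus head-to-tail orientation or of the C7 configuration.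
- Against it: ring expansion requires the endocyclic enol of A5, while 2-acylcyclopentanones favour the exocyclic enol, which would lead to chain extension instead.
- Against it: A6 is a gas at room temperature, three carbonyl groups must later be told apart, and A5 is itself a multi-step enantioselective target.
- Comparison: the chosen plan gives every stereocentre a defined source, at the price of a longer linear sequence and an unprecedented C–H step. The alternative is shorter on paper but puts its risk in the step that sets C7 and the ring size.

Key step: step 8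

Remarks:
- Guaiane numbering is used only as a positional frame, and every stereocentre is stated explicitly. α/β refer to the usual drawing (five-membered ring left, C10 at the top, β toward the viewer).
- In that frame the target is (1R,3R,4S,5S,7S,8R,10R): 1α-H, 5β-H, 7β-H (isopropyl α), 3α,4α-epoxide (4-methyl β), 8β-ester, 10α-OH (10-methyl β).
- Assumption: the base-mediated annulation of step 2 follows the known preference of 2-methyl-5-alkylcyclohexanones for the 10-epi (angular methyl trans to the C7 substituent) series.

## Route

Step 1
Reactants: 1 (S)-(+)-carvone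
Product: 2 (5S)-2-methyl-5-(propan-2-yl)cyclohexan-1-one (carvomenthone, mixture of C2 epimers)
Conditions: H2 (1 atm), Pd/C, EtOAc, rt
Reagents that add atoms: none
Why: Heterogeneous hydrogenation saturates both C=C bonds; the C5 stereocentre is not involved, and the C2 epimer mixture does not matter because C2 becomes the enolate carbon in step 2.

Step 2
Reactants: 2 (5S)-2-methyl-5-(propan-2-yl)cyclohexan-1-one; 3 ethyl vinyl ketone
Product: 6 (4aS,7S)-1,4a-dimethyl-7-(propan-2-yl)-4,4a,5,6,7,8-hexahydronaphthalen-2(3H)-one, via Michael diketone 4 (not isolated), via aldol ketol 5 (not isolated)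
Conditions: KOH, EtOH/Et2O, 0 °C; then KOH, EtOH, reflux
Reagents that add atoms: none
Why: Robinson annulation: the more substituted enolate should add to the enone along the chair-like axial trajectory with the isopropyl equatorial, so the chain enters cis to the isopropyl and the angular methyl ends trans to it; aldol closure and dehydration give the enone, and the minor diastereomer should be removable at the ketol or enone stage.

Step 3
Reactants: 6 (4aS,7S)-1,4a-dimethyl-7-(propan-2-yl)-4,4a,5,6,7,8-hexahydronaphthalen-2(3H)-one
Product: 7 (4aS,7S)-1,4a-dimethyl-7-(propan-2-yl)-5,6,7,8-tetrahydronaphthalen-2(4aH)-one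
Conditions: DDQ, dioxane, reflux
Reagents that add atoms: none
Why: DDQ dehydrogenation of a 4-en-3-one under neutral conditions should remove hydride from C1 of the 2,4-dienol and give the cross-conjugated 1,4-dien-3-one; no stereocentre is touched.

Step 4
Reactants: 7 (4aS,7S)-1,4a-dimethyl-7-(propan-2-yl)-5,6,7,8-tetrahydronaphthalen-2(4aH)-one
Product: 8 10α-hydroxy-1αH,7βH-guai-4-en-3-one (10-methyl β; hydroxyl cis to H-1)
Conditions: hν (Hg lamp, Pyrex), 45% aq AcOH, rt
Reagents that add atoms: water, O
Why: Cross-conjugated cyclohexadienone photorearrangement of the santonin type: C1–C5 bonding gives a cyclopropyl zwitterion, and after protonation water opens it at C10 with inversion as C5–C10 breaks; the 4-methyl group favours the 5/7 product over the spiro product, and the angular methyl dictates both the C10 configuration and H-1 cis to the new hydroxyl.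

Step 5
Reactants: 8 10α-hydroxy-1αH,7βH-guai-4-en-3-one
Product: 9 10α-hydroxy-1αH,4αH,5βH,7βH-guaian-3-one (trans-fused; 4-methyl β)
Conditions: Li, NH3(l), THF, −78 °C; NH4Cl; then NaOMe, MeOH, rt
Reagents that add atoms: none
Why: Dissolving-metal enone reduction: the β-carbon C5 should be protonated perpendicular to the enolate plane on the face that leaves C6 and C10 both pseudo-equatorial, giving H-5 trans to H-1; the enolate is protonated on work-up, and base equilibration puts the C4 methyl trans to C6.

Step 6
Reactants: 9 10α-hydroxy-1αH,4αH,5βH,7βH-guaian-3-one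
Product: 10 3,3-(ethylenedioxy)-1αH,4αH,5βH,7βH-guaian-10α-ol
Conditions: ethylene glycol, PPTS, benzene, reflux (Dean–Stark)
Reagents that add atoms: ethylene glycol, OCCO
Why: Acid-catalysed ketalisation with azeotropic water removal; PPTS should be mild enough for the tertiary alcohol, and C4 stays at its thermodynamic configuration.

Step 7
Reactants: 10 3,3-(ethylenedioxy)-1αH,4αH,5βH,7βH-guaian-10α-ol; 11 diethylsilane
Product: 12 10α-[diethyl(hydrido)silyloxy]-3,3-(ethylenedioxy)-1αH,4αH,5βH,7βH-guaiane
Conditions: 11 (1.5 equiv), [Ir(cod)OMe]2 (0.5 mol%), THF, 60 °C; volatiles removed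
Reagents that add atoms: none
Why: Iridium-catalysed dehydrogenative O-silylation of an alcohol with a dihydrosilane; the excess silane keeps the product at the mono-alkoxy(hydrido)silane stage and is stripped off with the hydrogen before step 8.

Step 8
Reactants: 12 10α-[diethyl(hydrido)silyloxy]-3,3-(ethylenedioxy)-1αH,4αH,5βH,7βH-guaiane
Product: 13 oxasilolane bridging C10–O and C8 (8α-silyl, 10α-oxy; Si(Et)2 joined to C8 and to the C10 oxygen), 3-ketal retained
Conditions: [Ir(cod)OMe]2 (2 mol%), 3,4,7,8-tetramethyl-1,10-phenanthroline (5 mol%), norbornene (1.5 equiv), THF, 110 °C, sealed tube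
Reagents that add atoms: none
Why: Proposed new method: the closest known reaction type is the [Ir(cod)OMe]2/tetramethylphenanthroline-catalysed γ-silylation of secondary C–H bonds of tertiary-alcohol diethyl(hydrido)silyl ethers, which after oxidation gives 1,3-diols; it has not been shown for a ring methylene lying across a seven-membered ring from the carbinol in competition with a second γ-methylene. Mechanistically the Si–H bond adds to iridium, norbornene takes up the hydride and later the C–H hydrogen as norbornane, the silyl-bound metal cleaves the γ C8–H bond through a six-membered iridacycle (Ir, Si, O, C10, C9, C8) in what should be the turnover-limiting step, and C–Si reductive elimination releases the product. The ring closed is the five-membered 1,2-oxasilolane (Si, O, C10, C9, C8), formed in a γ-selective, cis-bridging mode across C8 and C10 of the cycloheptane, giving a 7-oxa-8-silabicyclo[4.2.1]nonane. The new C8 stereocentre is controlled by the tether: only the 8α-hydrogen, cis to the C10 oxygen, can reach silicon, and silicon takes its place. The step needs C8 over C2: reaction at C2 would require an oxasilolane trans-fused across C1–C10 (the C10 oxygen is α, C2 leaves C1 on the β side) and cleavage of a C–H bond neopentyl to the dioxolane carbon, while the tertiary C5–H points to the β face and is too hindered for this catalyst. The reacting C8–H is axial in the chair-like conformer that keeps the C7 isopropyl equatorial, so the cis isopropyl flanks it without covering it. No primary γ C–H bond, the preferred site of this catalyst, is present.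

Step 9
Reactants: 13 oxasilolane bridging C10–O and C8
Product: 14 3,3-(ethylenedioxy)-1αH,4αH,5βH,7βH-guaiane-8α,10α-diol (cis-1,3-diol)
Conditions: t-BuOOH, CsOH·H2O, TBAF, DMF, 70 °C
Reagents that add atoms: tert-butyl hydroperoxide, CC(C)(C)OO
Why: Tamao–Fleming oxidation of the alkoxydialkylsilane under the basic hydroperoxide/fluoride conditions used for hindered secondary C–Si bonds; C8 migrates from silicon to oxygen with retention, so the diol is cis, and the ketal is stable to base.

Step 10
Reactants: 14 3,3-(ethylenedioxy)-1αH,4αH,5βH,7βH-guaiane-8α,10α-diol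
Product: 15 8α,10α-dihydroxy-1αH,4αH,5βH,7βH-guaian-3-one
Conditions: aq HCl (1 M), THF, rt
Reagents that add atoms: water, O
Why: Acid hydrolysis of the dioxolane; dilute acid at room temperature should leave the tertiary alcohol intact, and C4 remains at its thermodynamic configuration.

Step 11
Reactants: 15 8α,10α-dihydroxy-1αH,4αH,5βH,7βH-guaian-3-one
Product: 16 3,8α,10α-tris(trimethylsilyloxy)-1αH,5βH,7βH-guai-3-ene
Conditions: TMSCl, NaI, Et3N, MeCN, rt
Reagents that add atoms: chlorotrimethylsilane, C[Si](C)(C)Cl
Why: Thermodynamic silyl enol ether formation with iodotrimethylsilane made in the flask: under these equilibrating conditions a 2-methylcyclopentanone should give mainly the more substituted C3=C4 enol ether, and the same reagent caps both hydroxyls.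

Step 12
Reactants: 16 3,8α,10α-tris(trimethylsilyloxy)-1αH,5βH,7βH-guai-3-ene
Product: 18 8α,10α-bis(trimethylsilyloxy)-1αH,5βH,7βH-guai-3-en-3-yl trifluoromethanesulfonate, via lithium enolate 17 (not isolated)
Conditions: MeLi (1.05 equiv), THF, 0 °C; then PhNTf2, −78 to 0 °C; NH4Cl
Reagents that add atoms: N-phenylbis(trifluoromethanesulfonimide), O=S(=O)(N(c1ccccc1)S(=O)(=O)C(F)(F)F)C(F)(F)F
Why: MeLi cleaves the enol O–Si bond much faster than the alkyl O–Si bonds and gives the lithium enolate without loss of regiochemistry; O-sulfonylation with PhNTf2 is the standard enolate-to-enol-triflate conversion, and no ester or free hydroxyl is present at this stage.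

Step 13
Reactants: 18 8α,10α-bis(trimethylsilyloxy)-1αH,5βH,7βH-guai-3-en-3-yl trifluoromethanesulfonate
Product: 20 1αH,5βH,7βH-guai-3-ene-8α,10α-diol, via bis-silyl alkene 19 (not isolated)
Conditions: Pd(OAc)2, PPh3, HCO2H, Bu3N, DMF, 60 °C; then K2CO3, MeOH, rt
Reagents that add atoms: none
Why: Palladium-catalysed formate reduction of an enol triflate (oxidative addition to zerovalent palladium, decarboxylation of formate, C–H reductive elimination) replaces OTf by H without moving the double bond; methanolysis then removes both trimethylsilyl ethers.

Step 14
Reactants: 21 4-hydroxybenzoic acid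
Product: 23 4-(tert-butyldimethylsilyloxy)benzoic acid, via bis-silylated acid 22 (not isolated)
Conditions: TBSCl (2.2 equiv), imidazole, DMF, rt; then AcOH/THF/H2O, rt
Reagents that add atoms: tert-butyldimethylsilyl chloride, CC(C)(C)[Si](C)(C)Cl
Why: Silylation of both acidic groups followed by selective hydrolysis of the much more labile silyl ester leaves the aryl silyl ether.

Step 15
Reactants: 20 1αH,5βH,7βH-guai-3-ene-8α,10α-diol; 23 4-(tert-butyldimethylsilyloxy)benzoic acid
Product: 24 10α-hydroxy-1αH,5βH,7βH-guai-3-en-8β-yl 4-(tert-butyldimethylsilyloxy)benzoate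
Conditions: PPh3, DIAD, toluene, 0 °C to rt
Reagents that add atoms: none
Why: Mitsunobu esterification: the secondary C8 oxygen is activated as its oxyphosphonium and displaced by the carboxylate from the β face, anti to the C7 isopropyl, with inversion, which sets the ester trans to the C10 hydroxyl; the tertiary hydroxyl cannot be displaced and, being cis, cannot attack C8 from the rear.

Step 16
Reactants: 24 10α-hydroxy-1αH,5βH,7βH-guai-3-en-8β-yl 4-(tert-butyldimethylsilyloxy)benzoate
Product: 25 3α,4α-epoxy-10α-hydroxy-1αH,5βH,7βH-guaian-8β-yl 4-(tert-butyldimethylsilyloxy)benzoate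
Conditions: VO(acac)2 (5 mol%), t-BuOOH, CH2Cl2, rt
Reagents that add atoms: tert-butyl hydroperoxide, CC(C)(C)OO
Why: Hydroxyl-directed vanadium-catalysed epoxidation of a bishomoallylic alcohol: the vanadium alkylperoxide bound to the C10 alkoxide should deliver oxygen to the α face of C3=C4, setting C3 and C4; the epoxide is cis to the hydroxyl, so the hydroxyl cannot open it from the rear.

Step 17
Reactants: 25 3α,4α-epoxy-10α-hydroxy-1αH,5βH,7βH-guaian-8β-yl 4-(tert-butyldimethylsilyloxy)benzoate
Product: 26 (1R,3R,4S,5S,7S,8R,10R)-3,4-epoxy-10-hydroxyguaian-8-yl 4-hydroxybenzoate (CNP0225095.2)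
Conditions: TBAF, AcOH, THF, 0 °C
Reagents that add atoms: none
Why: Fluoride cleavage of the aryl silyl ether; the acetic acid buffer should keep the phenoxide from attacking the ester and leaves the epoxide and tertiary alcohol untouched.

## Compound list

1 | (S)-(+)-carvone | CC1=CC[C@@H](CC1=O)C(C)=C | starting material
2 | (5S)-2-methyl-5-(propan-2-yl)cyclohexan-1-one (C2 epimer mixture) | CC1CC[C@@H](CC1=O)C(C)C | intermediate
3 | ethyl vinyl ketone | CCC(=O)C=C | starting material
4 | (2S,5S)-2-methyl-2-(3-oxopentyl)-5-(propan-2-yl)cyclohexan-1-one (chain cis to isopropyl) | CCC(=O)CC[C@]1(C)CC[C@H](C(C)C)CC1=O | intermediate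
5 | 5-hydroxy-4,10-dimethyl-7-(propan-2-yl)decalin-3-one ketol (eudesmane numbering; 10-methyl trans to 7-isopropyl; C4 and C5 as formed) | CC1C(=O)CC[C@]2(C)CC[C@H](C(C)C)CC12O | intermediate
6 | (4aS,7S)-1,4a-dimethyl-7-(propan-2-yl)-4,4a,5,6,7,8-hexahydronaphthalen-2(3H)-one | CC1=C2C[C@@H](C(C)C)CC[C@@]2(C)CCC1=O | intermediate
7 | (4aS,7S)-1,4a-dimethyl-7-(propan-2-yl)-5,6,7,8-tetrahydronaphthalen-2(4aH)-one | CC1=C2C[C@@H](C(C)C)CC[C@@]2(C)C=CC1=O | intermediate
8 | 10α-hydroxy-1αH,7βH-guai-4-en-3-one | CC(C)[C@@H]1CC2=C(C)C(=O)C[C@H]2[C@](C)(O)CC1 | intermediate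
9 | 10α-hydroxy-1αH,4αH,5βH,7βH-guaian-3-one | CC(C)[C@@H]1C[C@H]2[C@@H](CC(=O)[C@@H]2C)[C@](C)(O)CC1 | intermediate
10 | 3,3-(ethylenedioxy)-1αH,4αH,5βH,7βH-guaian-10α-ol | CC(C)[C@@H]1C[C@H]2[C@@H](CC3(OCCO3)[C@@H]2C)[C@](C)(O)CC1 | intermediate
11 | diethylsilane | CC[SiH2]CC | starting material
12 | 10α-[diethyl(hydrido)silyloxy]-3,3-(ethylenedioxy)-1αH,4αH,5βH,7βH-guaiane | CC(C)[C@@H]1C[C@H]2[C@@H](CC3(OCCO3)[C@@H]2C)[C@](C)(O[SiH](CC)CC)CC1 | intermediate
13 | oxasilolane bridging C10–O and C8 (8α-Si, 10α-O), 3-ketal | CC(C)[C@@H]1C[C@H]2[C@@H](CC3(OCCO3)[C@@H]2C)[C@@]4(C)C[C@@H]1[Si](CC)(CC)O4 | intermediate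
14 | 3,3-(ethylenedioxy)-1αH,4αH,5βH,7βH-guaiane-8α,10α-diol | CC(C)[C@@H]1C[C@H]2[C@@H](CC3(OCCO3)[C@@H]2C)[C@](C)(O)C[C@@H]1O | intermediate
15 | 8α,10α-dihydroxy-1αH,4αH,5βH,7βH-guaian-3-one | CC(C)[C@@H]1C[C@H]2[C@@H](CC(=O)[C@@H]2C)[C@](C)(O)C[C@@H]1O | intermediate
16 | 3,8α,10α-tris(trimethylsilyloxy)-1αH,5βH,7βH-guai-3-ene | CC(C)[C@@H]1C[C@H]2[C@@H](CC(O[Si](C)(C)C)=C2C)[C@](C)(O[Si](C)(C)C)C[C@@H]1O[Si](C)(C)C | intermediate
17 | lithium 8α,10α-bis(trimethylsilyloxy)-1αH,5βH,7βH-guai-3-en-3-olate | CC(C)[C@@H]1C[C@H]2[C@@H](CC(O[Li])=C2C)[C@](C)(O[Si](C)(C)C)C[C@@H]1O[Si](C)(C)C | intermediate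
18 | 8α,10α-bis(trimethylsilyloxy)-1αH,5βH,7βH-guai-3-en-3-yl trifluoromethanesulfonate | CC(C)[C@@H]1C[C@H]2[C@@H](CC(OS(=O)(=O)C(F)(F)F)=C2C)[C@](C)(O[Si](C)(C)C)C[C@@H]1O[Si](C)(C)C | intermediate
19 | 8α,10α-bis(trimethylsilyloxy)-1αH,5βH,7βH-guai-3-ene | CC(C)[C@@H]1C[C@H]2[C@@H](CC=C2C)[C@](C)(O[Si](C)(C)C)C[C@@H]1O[Si](C)(C)C | intermediate
20 | 1αH,5βH,7βH-guai-3-ene-8α,10α-diol | CC(C)[C@@H]1C[C@H]2[C@@H](CC=C2C)[C@](C)(O)C[C@@H]1O | intermediate
21 | 4-hydroxybenzoic acid | OC(=O)c1ccc(O)cc1 | starting material
22 | tert-butyldimethylsilyl 4-(tert-butyldimethylsilyloxy)benzoate | CC(C)(C)[Si](C)(C)OC(=O)c1ccc(O[Si](C)(C)C(C)(C)C)cc1 | intermediate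
23 | 4-(tert-butyldimethylsilyloxy)benzoic acid | CC(C)(C)[Si](C)(C)Oc1ccc(cc1)C(O)=O | intermediate
24 | 10α-hydroxy-1αH,5βH,7βH-guai-3-en-8β-yl 4-(tert-butyldimethylsilyloxy)benzoate | CC(C)[C@@H]1C[C@H]2[C@@H](CC=C2C)[C@](C)(O)C[C@H]1OC(=O)c1ccc(O[Si](C)(C)C(C)(C)C)cc1 | intermediate
25 | 3α,4α-epoxy-10α-hydroxy-1αH,5βH,7βH-guaian-8β-yl 4-(tert-butyldimethylsilyloxy)benzoate | CC(C)[C@@H]1C[C@H]2[C@@H](C[C@H]3O[C@]32C)[C@](C)(O)C[C@H]1OC(=O)c1ccc(O[Si](C)(C)C(C)(C)C)cc1 | intermediate
26 | (1R,3R,4S,5S,7S,8R,10R)-3,4-epoxy-10-hydroxyguaian-8-yl 4-hydroxybenzoate | CC(C)[C@@H]1C[C@H]2[C@@H](C[C@H]3O[C@]32C)[C@](C)(O)C[C@H]1OC(=O)c1ccc(O)cc1 | target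

## Step count and least certain steps

Total step count: 17. Longest linear sequence: 16 (steps 1–13 and 15–17, from (S)-carvone); step 14 is a one-step side branch.

**Step 8 (key step).** Most likely failures are: no C–H cleavage, because the ring methylene is reached only in the conformer with the C10–O and C8–H bonds both axial and it adjoins the isopropyl-bearing carbon; competing silylation at C2; or redistribution of the silyl ether at 110 °C.

The fallback uses known chemistry, a carbamate-directed radical γ-bromination of the Hofmann–Löffler–Freytag type followed by carbonate closure. It sets out from 10 and returns at 14. 10 is treated with 2,2,2-trifluoroethyl isocyanate to give the N-(2,2,2-trifluoroethyl)carbamate F1. N-Bromination with acetyl hypobromite and irradiation generate the amidyl radical, which should take the 8α-hydrogen through a seven-membered transition state; the C2 hydrogens next to the ketal are inductively deactivated toward this electrophilic radical. Bromine transfer anti to the isopropyl gives the 8β-bromide F2. Ag2CO3 then assists displacement of bromide by the carbamate carbonyl oxygen with inversion, and hydrolysis of the iminocarbonate gives the 8α,10α-cyclic carbonate F3. K2CO3 in methanol releases 14.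

**Step 5 (ring fusion).** Protonation of C5 may occur on the wrong face, for example by intramolecular proton delivery from the C10 hydroxyl, because cis- and trans-hydroazulenes differ little in energy; this would give the cis-fused ketone.

The fallback sets out from 8 and returns at 9. Reduction with NaBH4/CeCl3·7H2O, with hydride entering from the side of H-1, gives the allylic alcohol 1αH,7βH-guai-4-ene-3β,10α-diol F4. Hydrogenation with [Ir(cod)(PCy3)(py)]PF6, directed by the nearer allylic 3β-hydroxyl, adds hydrogen to the β face and gives 1αH,4βH,5βH,7βH-guaiane-3β,10α-diol F5 with H-5 trans to H-1. Dess–Martin oxidation of the secondary alcohol gives the 4-epimeric ketone F6, which NaOMe equilibrates to 9.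

**Step 11 (regiochemistry of enolisation).** Enolisation toward C2 would give a regioisomeric enol ether and, after steps 12 and 13, the C2=C3 olefin; thermodynamic control in a 2-methylcyclopentanone is good but not complete.

The fallback takes the regiochemistry from the enone. It sets out from 8 and returns at 20. Li/NH3 reduction of 8 and trapping of the resulting enolate in the same flask with PhNTf2 gives the enol triflate F7, 10α-hydroxy-1αH,5βH,7βH-guai-3-en-3-yl triflate. Pd(OAc)2/PPh3/HCO2H/Bu3N reduction gives 1αH,5βH,7βH-guai-3-en-10α-ol F8. Silylation as in step 7 gives the diethyl(hydrido)silyl ether F9, the conditions of step 8 give the olefin-bearing oxasilolane F10, and the conditions of step 9 give 20. This is four steps shorter. The price is that the olefin must survive the iridium hydride and that C2 becomes allylic, which is why the ketal is used in the main route.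

**Step 15 (Mitsunobu inversion).** Anti elimination of the axial oxyphosphonium toward C7, or acyl transfer with retention through an acyloxyphosphonium, may compete with SN2 displacement at this hindered carbinol.

The fallback sets out from 20 and returns at 24. Dess–Martin oxidation (NaHCO3 buffer) of the secondary alcohol gives the β-hydroxy ketone 10α-hydroxy-1αH,5βH,7βH-guai-3-en-8-one F11. Reduction with Me4NBH(OAc)3 in MeCN/AcOH at low temperature, with hydride delivered from the C10 oxygen, gives the anti diol 1αH,5βH,7βH-guai-3-ene-8β,10α-diol F12; this is also the isomer with the oxygen trans to the isopropyl. Acylation of the secondary hydroxyl with 23 (DCC, DMAP) then gives 24 with retention.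

**Step 16 (face of epoxidation).** Direction by a bishomoallylic tertiary hydroxyl may be too weak, and the reagent may then attack the β face, anti to the allylic C6 substituent.

The fallback sets out from 24 and returns at 25. NBS in aqueous THF forms the bromonium ion on the face preferred by an undirected electrophile (β), and water opens it at the more substituted C4 from the α face, giving the bromohydrin F13 (3β-bromo-4α-hydroxy). DBU then closes the α-epoxide 25 by displacement of bromide.

## Further compounds

F1 | step 8 | 3,3-(ethylenedioxy)-1αH,4αH,5βH,7βH-guaian-10α-yl N-(2,2,2-trifluoroethyl)carbamate | CC(C)[C@@H]1C[C@H]2[C@@H](CC3(OCCO3)[C@@H]2C)[C@](C)(OC(=O)NCC(F)(F)F)CC1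
F2 | step 8 | 8β-bromo-3,3-(ethylenedioxy)-1αH,4αH,5βH,7βH-guaian-10α-yl N-(2,2,2-trifluoroethyl)carbamate | CC(C)[C@@H]1C[C@H]2[C@@H](CC3(OCCO3)[C@@H]2C)[C@](C)(OC(=O)NCC(F)(F)F)C[C@H]1Br
F3 | step 8 | 3,3-(ethylenedioxy)-1αH,4αH,5βH,7βH-guaiane-8α,10α-diyl carbonate | CC(C)[C@@H]1C[C@H]2[C@@H](CC3(OCCO3)[C@@H]2C)[C@@]4(C)C[C@@H]1OC(=O)O4
F4 | step 5 | 1αH,7βH-guai-4-ene-3β,10α-diol | CC(C)[C@@H]1CC2=C(C)[C@@H](O)C[C@H]2[C@](C)(O)CC1
F5 | step 5 | 1αH,4βH,5βH,7βH-guaiane-3β,10α-diol | CC(C)[C@@H]1C[C@H]2[C@@H](C[C@H](O)[C@H]2C)[C@](C)(O)CC1
F6 | step 5 | 10α-hydroxy-1αH,4βH,5βH,7βH-guaian-3-one (C4 epimer of 9) | CC(C)[C@@H]1C[C@H]2[C@@H](CC(=O)[C@H]2C)[C@](C)(O)CC1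
F7 | step 11 | 10α-hydroxy-1αH,5βH,7βH-guai-3-en-3-yl trifluoromethanesulfonate | CC(C)[C@@H]1C[C@H]2[C@@H](CC(OS(=O)(=O)C(F)(F)F)=C2C)[C@](C)(O)CC1
F8 | step 11 | 1αH,5βH,7βH-guai-3-en-10α-ol | CC(C)[C@@H]1C[C@H]2[C@@H](CC=C2C)[C@](C)(O)CC1
F9 | step 11 | 10α-[diethyl(hydrido)silyloxy]-1αH,5βH,7βH-guai-3-ene | CC(C)[C@@H]1C[C@H]2[C@@H](CC=C2C)[C@](C)(O[SiH](CC)CC)CC1
F10 | step 11 | oxasilolane bridging C10–O and C8 of 1αH,5βH,7βH-guai-3-ene (8α-Si, 10α-O) | CC(C)[C@@H]1C[C@H]2[C@@H](CC=C2C)[C@@]3(C)C[C@@H]1[Si](CC)(CC)O3
F11 | step 15 | 10α-hydroxy-1αH,5βH,7βH-guai-3-en-8-one | CC(C)[C@@H]1C[C@H]2[C@@H](CC=C2C)[C@](C)(O)CC1=O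
F12 | step 15 | 1αH,5βH,7βH-guai-3-ene-8β,10α-diol | CC(C)[C@@H]1C[C@H]2[C@@H](CC=C2C)[C@](C)(O)C[C@H]1O
F13 | step 16 | 3β-bromo-4α,10α-dihydroxy-1αH,5βH,7βH-guaian-8β-yl 4-(tert-butyldimethylsilyloxy)benzoate | CC(C)[C@@H]1C[C@H]2[C@@H](C[C@H](Br)[C@@]2(C)O)[C@](C)(O)C[C@H]1OC(=O)c1ccc(O[Si](C)(C)C(C)(C)C)cc1
A1 | alternative 1 | 1-diazo-4-[4-methoxy-2-methyl-5-(propan-2-yl)phenyl]butan-2-one | [N-]=[N+]=CC(=O)CCc1cc(C(C)C)c(OC)cc1C
A2 | alternative 1 | 8-methoxy-15-nor-guaia-1(10),6,8-trien-4-one | CC(C)C1=C[C@@H]2C(=O)CCC2=C(C)C=C1OC
A3 | alternative 2 | (E)-4-(benzyloxy)-2,6-dimethyl-10-(triethylsilyloxy)dodec-6-en-11-yn-3-one | CC(C)C(=O)[C@H](OCc1ccccc1)C/C(C)=C/CC[C@H](O[Si](CC)(CC)CC)C#C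
A4 | alternative 2 | 8-(benzyloxy)-7,10-epoxy-4-(triethylsilyloxy)-15-nor-guai-5-ene | CC(C)[C@]12C=C3[C@@H](O[Si](CC)(CC)CC)CC[C@H]3[C@](C)(O1)C[C@H]2OCc1ccccc1
A5 | alternative 3 | 2-acetyl-3-allyl-4-methyl-4-(tert-butyldimethylsilyloxy)cyclopentan-1-one | CC(=O)C1C(=O)C[C@@](C)(O[Si](C)(C)C(C)(C)C)[C@@H]1CC=C
A6 | alternative 3 | 3-methylbut-1-ene | CC(C)C=C
A7 | alternative 3 | 4-acetyl-5-allyl-2-isopropyl-6-methyl-6-(tert-butyldimethylsilyloxy)cycloheptan-1-one | CC(C)[C@@H]1C[C@H](C(C)=O)[C@@H](CC=C)[C@](C)(O[Si](C)(C)C(C)(C)C)CC1=O
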